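Cuts: first the 7''-O-methyl group, which leads back to a C2-symmetric tetraol. Then O1–C8a and C4–C4a are cut in both halves at once, and last the central C3–C3'' bond.
Enabling feature: each ring A is tied to its ring C only through two neighbouring carbons, C8a (to O1) and C4a (to C4, flanked by the 5-oxygen). This is the imprint of a nucleophile and an electrophile added across a 3,5-dioxygenated benzyne. What remains, C2–C3–C3''–C2'' with C4, C4'' and the two rings B, is an 8,8'-lignan chain.
Forward order: C3–C3'' is made by oxidative dimerisation of an enolate. Two gamma-lactone rings are closed by benzylic oxidation and opened again to a bis(hydroxy amide). Both rings A are then fused on and both rings C closed in one flask, followed by debenzylation and one O-methylation.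
Stereochemistry: C3 and C3'' come from an (S)-4-benzyloxazolidinone auxiliary. C2 and C2'' come from substrate-controlled closure of the cis-fused dilactone with both aryl groups exo. This relation becomes 2,3-cis once the C2–C3 bond is turned so that O1 lies over C4 instead of over C3''.
After the dilactone no bond to a stereocentre is made or broken, and the labile cis,cis diketone meets neither acid nor base.

Key step: step 9

Remark: flavanone numbering (O1, C2, C3, C4, C4a, C5–C8, C8a; double primes for the second half) is used for all intermediates. The target SMILES is read as (2S,3S,2''S,3''S) with H-2 and H-3 cis in both halves.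

Step 1
Reactants: 1 phloroglucinol
Product: 2 3,5-bis(benzyloxy)phenol
Conditions: BnBr (2.0 equiv), K2CO3, DMF, rt; chromatography
Reagents that add atoms: benzyl bromide, BrCc1ccccc1
Why: Williamson etherification with two equivalents of halide gives a statistical set of ethers, and the wanted di-ether, which still carries one acidic OH, is separated by chromatography from the mono- and tri-ethers.

Step 2
Reactants: 2 3,5-bis(benzyloxy)phenol
Product: 3 3,5-bis(benzyloxy)-2-iodophenol
Conditions: N-iodosuccinimide (1.0 equiv), CH2Cl2, −78 → 0 °C, dark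
Reagents that add atoms: N-iodosuccinimide, O=C1CCC(=O)N1I
Why: Electrophilic aromatic iodination of this phloroglucinol-type ring is fast in the cold, and the site between OH and OBn, next to the hydrogen-bond-donating OH and less hemmed in than the site between the two benzyloxy groups, should be iodinated first, the minor 4-iodo isomer being removed by chromatography.

Step 3
Reactants: 3 3,5-bis(benzyloxy)-2-iodophenol
Product: 4 3,5-bis(benzyloxy)-2-iodophenyl trifluoromethanesulfonate
Conditions: Tf2O, pyridine, CH2Cl2, 0 °C
Reagents that add atoms: trifluoromethanesulfonic anhydride, O=S(=O)(OS(=O)(=O)C(F)(F)F)C(F)(F)F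
Why: O-Sulfonylation of a phenol with Tf2O and pyridine is routine, touches neither the aryl iodide nor the benzyl ethers, and gives an ortho-iodoaryl triflate, an established class of aryne precursor.

Step 4
Reactants: 5 3-(4-methoxyphenyl)propanoic acid; 6 (S)-4-benzyloxazolidin-2-one
Product: 8 (S)-4-benzyl-3-[3-(4-methoxyphenyl)propanoyl]oxazolidin-2-one, via mixed pivalic anhydride 7 (not isolated)
Conditions: PivCl, Et3N, THF, −20 → 0 °C; then LiCl, 6, rt
Reagents that add atoms: none
Why: N-Acylation of the oxazolidinone through a mixed pivalic anhydride with LiCl activation is standard, attack going to the unhindered carbonyl group of 7, and no stereocentre is formed.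

Step 5
Reactants: 8 (S)-4-benzyl-3-[3-(4-methoxyphenyl)propanoyl]oxazolidin-2-one (two molecules)
Product: 10 (2R,3R)-1,4-bis[(S)-4-benzyl-2-oxooxazolidin-3-yl]-2,3-bis(4-methoxybenzyl)butane-1,4-dione, via lithium Z-enolate 9 (not isolated)
Conditions: LiN(iPr)2 (1.05 equiv), THF, −78 °C; TiCl4 (1.1 equiv), −78 °C → rt
Reagents that add atoms: none
Why: Oxidative homocoupling of an imide enolate: the chelated Z-enolate 9 is oxidised by one electron by tetravalent titanium, which ends as trivalent titanium, and the two alpha carbons join on the enolate face turned away from the benzyl group of the auxiliary (the face also used in alkylations), which should make the (R,R)-dimer the main product, freed from its diastereomers by crystallisation.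

Step 6
Reactants: 10 (R,R)-bis-imide
Product: 12 (2R,3R)-2,3-bis(4-methoxybenzyl)succinic acid, via bis(peroxy acid) 11 (not isolated)
Conditions: LiOH, 30% H2O2, THF/H2O, 0 °C; aq Na2SO3; HCl to pH 2
Reagents that add atoms: hydrogen peroxide, OO
Why: Hydroperoxide cleavage of N-acyl oxazolidinones attacks the exocyclic carbonyl groups only, is too mild to epimerise the alpha carbons, returns the auxiliary, and the peroxy acid 11 is reduced by sulfite before acidification.

Step 7
Reactants: 12 (2R,3R)-2,3-bis(4-methoxybenzyl)succinic acid
Product: 13 (1S,2S,5S,6S)-2,6-bis(4-methoxyphenyl)-3,7-dioxabicyclo[3.3.0]octane-4,8-dione (cis-fused; both aryl groups exo)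
Conditions: DDQ (2.5 equiv), 4 Å MS, ClCH2CH2Cl, 70 °C
Reagents that add atoms: none
Why: Oxidative benzylic C–H lactonisation of gamma-aryl carboxylic acids: DDQ takes a hydride from each CH2 group para to a methoxy group and the anisyl cation is caught by the carboxyl group in the gamma position (five-membered ring instead of a beta-lactone), the aryl group settling trans to the neighbouring carboxyl carbon and thus on the convex face of the cis-fused bicycle, so that C2 and C2'' are set as S by substrate control, as in the oxidative dimerisation of 4-alkoxycinnamic acids, which ends in the same double cation capture.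

Step 8
Reactants: 13 all-exo dilactone
Product: 14 (2S,3S)-2,3-bis[(S)-hydroxy(4-methoxyphenyl)methyl]-N,N'-dimethoxy-N,N'-dimethylsuccinamide
Conditions: MeNH(OMe)·HCl (6 equiv), iPrMgCl (12 equiv), THF, −20 → 0 °C; pH 7 phosphate buffer, 0 °C; used the same day
Reagents that add atoms: N,O-dimethylhydroxylamine hydrochloride, CNOC.Cl
Why: Aminolysis of lactones by the chloromagnesium amide of N,O-dimethylhydroxylamine breaks only the acyl–oxygen bonds, so all four stereocentres are kept, and it avoids aluminium Lewis acids that could ionise the anisyl C–O bonds, while cold neutral work-up and immediate use guard against closure back to the lactone.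

Step 9
Reactants: 14 bis(hydroxy amide); 4 3,5-bis(benzyloxy)-2-iodophenyl trifluoromethanesulfonate (two molecules)
Product: 19 (2S,3S,2''S,3''S)-5,7,5'',7''-tetrakis(benzyloxy)-4',4'''-dimethoxy-3,3''-biflavanone, via dilithium dialkoxide 15 (not isolated), via 3,5-bis(benzyloxy)benzyne 16 (not isolated), via bis(aryllithium) 17 (not isolated), via bis(hemiaminal alkoxide) 18 (not isolated)
Conditions: n-BuLi (2.0 equiv), THF, −78 °C; 4 (2.3 equiv); Me3SiCH2MgCl (2.4 equiv) dropwise, −78 → −20 °C; cannulated into pH 7 phosphate buffer, 0 °C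
Reagents that add atoms: none
Why: Proposed new method: iodine–magnesium exchange on 4 and loss of triflate release aryne 16 beside dialkoxide 15, each alkoxide oxygen adds to the aryne carbon remote from the 3-benzyloxy group (O1–C8a), the aryl carbanion of 17, born between two oxygen substituents, adds to the amide carbonyl beta to that oxygen (C4a–C4), and the chelated adduct 18 holds until the cold buffer frees both ketones. The closest known reaction types are the phenoxide/aryne/ester annulation of salicylates to xanthones, the addition of magnesium thiolates and amides to arynes from ortho-iodoaryl sulfonates with trapping of the arylmagnesium, and the Parham cyclisation of aryllithiums onto N-methoxy-N-methylamides, whereas an aliphatic alkoxide as the nucleophile and a twofold run on one template are new. Each ring C closes 6-exo-trig at the amide carbonyl after an intermolecular O-arylation, and each ring A is fused on through its two former aryne carbons. No stereocentre of 19 is created, since C2, C3, C3'' and C2'' are carried over with retention because no bond to them is made or broken, and the two hemiaminal carbons of 18 vanish on quenching. The step needs regioselective attack on the unsymmetrical aryne, which the inductive and distortion effect of the 3-benzyloxy group secures (5,7-pattern), and capture by the beta amide rather than the gamma amide, which the six- against seven-membered ring size secures. Because O1 is arylated before C4 becomes a ketone and the ketones stay masked while base is present, retro-aldol cleavage, E1cB loss of aryloxide and epimerisation at C3 should be held back, and butane as the only conjugate acid leaves no proton source for 17.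

Step 10
Reactants: 19 tetra-O-benzyl cis,cis-biflavanone
Product: 20 (2S,3S,2''S,3''S)-5,7,5'',7''-tetrahydroxy-4',4'''-dimethoxy-3,3''-biflavanone
Conditions: H2 (1 atm), 10% Pd/C, EtOAc/THF, rt, stopped at the calculated uptake
Reagents that add atoms: none
Why: Catalytic hydrogenolysis of aryl benzyl ethers under neutral conditions is faster than cleavage of the cyclic C2–O1 bond or reduction of the aryl ketones, and in the absence of acid and base the cis relation at C2/C3 is not disturbed.

Step 11
Reactants: 20 C2-symmetric tetraol
Product: 21 (2S,3S,2''S,3''S)-5,7,5''-trihydroxy-7'',4',4'''-trimethoxy-3,3''-biflavanone (CNP0184936.4)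
Conditions: Me3SiCHN2 (0.9 equiv), toluene/MeOH, 0 °C; chromatography, recovered 20 recycled
Reagents that add atoms: (trimethylsilyl)diazomethane, C[Si](C)(C)C=[N+]=[N-]
Why: Base-free O-methylation of an acidic phenol by a diazoalkane: the 7-OH groups behave as vinylogous acids and react while the 5-OH groups are locked in hydrogen bonds to C4=O, the two 7-OH groups of C2-symmetric 20 are homotopic so that only one mono-ether can form, and a slight deficit of reagent keeps the bis-ether low and leaves 20 for recycling.

Compound list
1 | phloroglucinol | Oc1cc(O)cc(O)c1 | starting material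
2 | 3,5-bis(benzyloxy)phenol | Oc1cc(OCc2ccccc2)cc(OCc2ccccc2)c1 | intermediate
3 | 3,5-bis(benzyloxy)-2-iodophenol | Oc1cc(OCc2ccccc2)cc(OCc2ccccc2)c1I | intermediate
4 | 3,5-bis(benzyloxy)-2-iodophenyl trifluoromethanesulfonate | FC(F)(F)S(=O)(=O)Oc1cc(OCc2ccccc2)cc(OCc2ccccc2)c1I | intermediate
5 | 3-(4-methoxyphenyl)propanoic acid | COc1ccc(CCC(=O)O)cc1 | starting material
6 | (S)-4-benzyloxazolidin-2-one | O=C1N[C@@H](Cc2ccccc2)CO1 | starting material
7 | 3-(4-methoxyphenyl)propanoic pivalic anhydride | COc1ccc(CCC(=O)OC(=O)C(C)(C)C)cc1 | intermediate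
8 | (S)-4-benzyl-3-[3-(4-methoxyphenyl)propanoyl]oxazolidin-2-one | COc1ccc(CCC(=O)N2[C@@H](Cc3ccccc3)COC2=O)cc1 | intermediate
9 | lithium (Z)-enolate of 8 | COc1ccc(C/C=C(\[O-])N2[C@@H](Cc3ccccc3)COC2=O)cc1.[Li+] | intermediate
10 | (2R,3R)-1,4-bis[(S)-4-benzyl-2-oxooxazolidin-3-yl]-2,3-bis(4-methoxybenzyl)butane-1,4-dione | COc1ccc(C[C@@H](C(=O)N2[C@@H](Cc3ccccc3)COC2=O)[C@H](C(=O)N2[C@@H](Cc3ccccc3)COC2=O)Cc2ccc(OC)cc2)cc1 | intermediate
11 | (2R,3R)-2,3-bis(4-methoxybenzyl)butanediperoxoic acid | COc1ccc(C[C@@H](C(=O)OO)[C@H](C(=O)OO)Cc2ccc(OC)cc2)cc1 | intermediate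
12 | (2R,3R)-2,3-bis(4-methoxybenzyl)succinic acid | COc1ccc(C[C@@H](C(=O)O)[C@H](C(=O)O)Cc2ccc(OC)cc2)cc1 | intermediate
13 | (1S,2S,5S,6S)-2,6-bis(4-methoxyphenyl)-3,7-dioxabicyclo[3.3.0]octane-4,8-dione, cis-fused, both aryl groups exo | COc1ccc([C@H]2OC(=O)[C@H]3[C@@H]2C(=O)O[C@@H]3c2ccc(OC)cc2)cc1 | intermediate
14 | (2S,3S)-2,3-bis[(S)-hydroxy(4-methoxyphenyl)methyl]-N,N'-dimethoxy-N,N'-dimethylsuccinamide | COc1ccc([C@@H](O)[C@@H](C(=O)N(C)OC)[C@H](C(=O)N(C)OC)[C@H](O)c2ccc(OC)cc2)cc1 | intermediate
15 | dilithium dialkoxide of 14 | COc1ccc([C@@H]([O-])[C@@H](C(=O)N(C)OC)[C@H](C(=O)N(C)OC)[C@H]([O-])c2ccc(OC)cc2)cc1.[Li+].[Li+] | intermediate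
16 | 3,5-bis(benzyloxy)benzyne | C1#CC(OCc2ccccc2)=CC(OCc2ccccc2)=C1 | intermediate
17 | bis[3,5-bis(benzyloxy)-2-lithiophenyl] ether of 14 | COc1ccc([C@@H](Oc2cc(OCc3ccccc3)cc(OCc3ccccc3)c2[Li])[C@@H](C(=O)N(C)OC)[C@H](C(=O)N(C)OC)[C@H](Oc2cc(OCc3ccccc3)cc(OCc3ccccc3)c2[Li])c2ccc(OC)cc2)cc1 | intermediate
18 | dilithium salt of the doubly cyclised 4,4''-bis[methoxy(methyl)amino]-4,4''-diolate (C4 and C4'' unassigned, other centres as in 19) | COc1ccc([C@H]2Oc3cc(OCc4ccccc4)cc(OCc4ccccc4)c3C([O-])(N(C)OC)[C@H]2[C@@H]2C([O-])(N(C)OC)c3c(OCc4ccccc4)cc(OCc4ccccc4)cc3O[C@@H]2c2ccc(OC)cc2)cc1.[Li+].[Li+] | intermediate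
19 | (2S,3S,2''S,3''S)-5,7,5'',7''-tetrakis(benzyloxy)-4',4'''-dimethoxy-3,3''-biflavanone | COc1ccc([C@H]2Oc3cc(OCc4ccccc4)cc(OCc4ccccc4)c3C(=O)[C@H]2[C@@H]2C(=O)c3c(OCc4ccccc4)cc(OCc4ccccc4)cc3O[C@@H]2c2ccc(OC)cc2)cc1 | intermediate
20 | (2S,3S,2''S,3''S)-5,7,5'',7''-tetrahydroxy-4',4'''-dimethoxy-3,3''-biflavanone | COc1ccc([C@H]2Oc3cc(O)cc(O)c3C(=O)[C@H]2[C@@H]2C(=O)c3c(O)cc(O)cc3O[C@@H]2c2ccc(OC)cc2)cc1 | intermediate
21 | (2S,3S,2''S,3''S)-5,7,5''-trihydroxy-7'',4',4'''-trimethoxy-3,3''-biflavanone (CNP0184936.4) | COc1ccc([C@H]2Oc3cc(O)cc(O)c3C(=O)[C@H]2[C@@H]2C(=O)c3c(O)cc(OC)cc3O[C@@H]2c2ccc(OC)cc2)cc1 | target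

Total step count: 11. Longest linear sequence: 8 steps (steps 4 to 11, from 5). The ring A branch (steps 1 to 3) joins at step 9.

Steps most likely to fail

1. Step 9.
- What may go wrong:
  - The hindered secondary alkoxide may add to the aryne too slowly, so that the aryne is consumed by the Grignard trigger.
  - The aryl carbanion may take the proton at C3 or C2 through a cyclic transition state, which would be followed by E1cB loss of the aryloxide.
  - The alkoxide may close back onto the gamma amide.
  - The N–OMe group may lose formaldehyde under base.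
  - Only one of the two halves may annulate.
- Fallback (known reactions only), from 13 back to 19: 13 is reduced with iBu2AlH (CH2Cl2, −78 °C) to the bis-lactol F1. Separately, 1,3,5-trifluorobenzene is taken through two successive SNAr displacements with BnOH/NaH (DMF, heat) to 1,3-bis(benzyloxy)-5-fluorobenzene F2. N-Iodosuccinimide iodinates F2 at the open site between fluorine and a benzyloxy group to give the aryl iodide F3. Iodine–magnesium exchange (iPrMgCl·LiCl, THF, −40 °C) then gives the arylmagnesium chloride F4, which keeps its fluoride at this temperature. An excess of F4 (two equivalents are spent on the lactol OH groups and return F2) adds to the open hydroxy-aldehyde form of F1 (−40 → 0 °C, Grignard addition to a lactol) and gives the tetraol F5. The new C4 and C4'' carbinol configurations of F5 do not matter. KOtBu in THF/DMF at 60 °C closes both rings C by intramolecular SNAr of the C2 and C2'' alkoxides on the C8a–F carbons. The ring formed is six-membered, both benzyloxy groups are meta to fluorine, and C2 keeps its configuration. The product is the bis(flavan-4-ol) F6, in which no carbonyl group is present that base could use for retro-aldol cleavage. A NaHCO3-buffered Dess–Martin oxidation returns 19.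

2. Step 7.
- What may go wrong:
  - Hydride abstraction from a mono-methoxy arene that carries a beta carboxyl group may be sluggish.
  - The cation may lose the C3 proton, which erases that stereocentre.
  - The exo/endo selectivity of the capture may be poor.
- Fallback, from 12 back to 13: the ionic C–H oxidation is replaced by radical halogenation. 12 is esterified (MeOH, cat. H2SO4) to the dimethyl ester F7. Wohl–Ziegler bromination (N-bromosuccinimide, dibenzoyl peroxide, PhCF3, light, reflux) gives the bis(benzylic bromide) F8 as a mixture at the benzylic carbons. On further warming each anisyl carbon–bromine bond ionises, the gamma ester carbonyl oxygen captures the cation and bromide removes the methyl group. This delivers 13, which is purified from any endo isomer by crystallisation.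

3. Step 8.
- What may go wrong:
  - The second lactone may open incompletely.
  - The basic magnesium amide may enolise the lactone and epimerise C3.
  - The lactone rings may close again during work-up.
- Fallback, from 13 back to 14: the metal amide is replaced by an uncatalysed aminolysis with an alpha-effect nucleophile. 13 is stirred with N-methylhydroxylamine (from MeNHOH·HCl and Et3N, MeOH/THF, rt) to give the bis(N-hydroxy-N-methylamide) F9. Its two acidic N–OH groups are then O-methylated with Me3SiCHN2 (toluene/MeOH, 0 °C), the secondary alcohols staying free, to give 14.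

Further compounds
F1 | step 9 | (1S,2S,5S,6S)-2,6-bis(4-methoxyphenyl)-3,7-dioxabicyclo[3.3.0]octane-4,8-diol (bis-lactol, lactol carbons unassigned) | COc1ccc([C@H]2OC(O)[C@H]3[C@@H]2C(O)O[C@@H]3c2ccc(OC)cc2)cc1
F2 | step 9 | 1,3-bis(benzyloxy)-5-fluorobenzene | Fc1cc(OCc2ccccc2)cc(OCc2ccccc2)c1
F3 | step 9 | 1,5-bis(benzyloxy)-3-fluoro-2-iodobenzene | Fc1cc(OCc2ccccc2)cc(OCc2ccccc2)c1I
F4 | step 9 | [2,4-bis(benzyloxy)-6-fluorophenyl]magnesium chloride | Fc1cc(OCc2ccccc2)cc(OCc2ccccc2)c1[Mg]Cl
F5 | step 9 | (2S,3S)-1,4-bis[2,4-bis(benzyloxy)-6-fluorophenyl]-2,3-bis[(S)-hydroxy(4-methoxyphenyl)methyl]butane-1,4-diol (C1 and C4 carbinol centres unassigned) | COc1ccc([C@@H](O)[C@@H](C(O)c2c(F)cc(OCc3ccccc3)cc2OCc2ccccc2)[C@H](C(O)c2c(F)cc(OCc3ccccc3)cc2OCc2ccccc2)[C@H](O)c2ccc(OC)cc2)cc1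
F6 | step 9 | 5,7,5'',7''-tetrakis(benzyloxy)-4',4'''-dimethoxy-3,3''-biflavan-4,4''-diol (C2, C3, C3'', C2'' arranged in space as in 19; C4 and C4'' unassigned) | COc1ccc([C@H]2Oc3cc(OCc4ccccc4)cc(OCc4ccccc4)c3C(O)[C@H]2[C@@H]2C(O)c3c(OCc4ccccc4)cc(OCc4ccccc4)cc3O[C@@H]2c2ccc(OC)cc2)cc1
F7 | step 7 | dimethyl (2R,3R)-2,3-bis(4-methoxybenzyl)succinate | COc1ccc(C[C@@H](C(=O)OC)[C@H](C(=O)OC)Cc2ccc(OC)cc2)cc1
F8 | step 7 | dimethyl (2R,3R)-2,3-bis[bromo(4-methoxyphenyl)methyl]succinate (benzylic centres unassigned) | COc1ccc(C(Br)[C@@H](C(=O)OC)[C@H](C(=O)OC)C(Br)c2ccc(OC)cc2)cc1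
F9 | step 8 | (2S,3S)-N,N'-dihydroxy-2,3-bis[(S)-hydroxy(4-methoxyphenyl)methyl]-N,N'-dimethylsuccinamide | COc1ccc([C@@H](O)[C@@H](C(=O)N(C)O)[C@H](C(=O)N(C)O)[C@H](O)c2ccc(OC)cc2)cc1
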